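**Retrosynthetic overview**

1. Numbering: ring A = C1–C5 and C10, ring B = C5–C10, C11 = the OCH2 carbon on C9. The last bond made is the C11–O ether (Mitsunobu) between isofraxidin 20 and diol 19; 3-OH comes from a C3 ketone, the C8 methyl from a C8 methylidene, and C11–OH from a chiral pyrrolidine amide.
2. Key disconnection C1–C10: ring A is closed last onto ring B by oxidative opening of a cyclopropanol to a C1 radical, 6-endo addition to C10 and dehydrogenative termination. One operation should give ring A, the C3 ketone, the C10 stereocentre and the C5=C6 alkene.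
3. Enabling feature: C1 lies β to the oxygen-bearing C3 (C1–C2–C3(O) is an opened cyclopropanol), and C10 is the allylic ring-fusion carbon of the C5=C6 alkene. A C5=C10 alkene in ring B can therefore accept C1 at C10 and keep C5 sp2 by loss of H6.
4. Ring B with quaternary C9 comes from asymmetric Birch reduction–methylation of a 2-methoxybenzamide (ipso carbon = C9, C–OMe = C8). The arene comes from ester 1 by Kulinkovich reaction and ortho-lithiation/carboxylation.
5. Ring order: the coumarin rings are bought intact (20); ring B is made first (as an arene, then dearomatised); ring A is formed in the key step.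

Key step: step 9

Remark on the chemistry (assumption): the face on which the amide enolate is methylated in step 5 is taken to be the one drawn for 10 with the (R)-configured auxiliary 6. Should the auxiliary direct the other way, the (S)-enantiomer of 6 is used and nothing else changes.

**Route**

Step 1
Reactants: 1 methyl 2-(4-methoxyphenyl)-2-methylpropanoate
Product: 2 1-[2-(4-methoxyphenyl)propan-2-yl]cyclopropan-1-ol
Conditions: EtMgBr (2.5 equiv), Ti(OiPr)4 (20 mol %), THF, 0 °C to rt; aq. NH4Cl
Reagents that add atoms: ethylmagnesium bromide CC[Mg]Br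
Why: Kulinkovich reaction, in which the titanium-catalysed twofold alkylation of the ester carbonyl by one C2 unit from EtMgBr installs C1 and C2 as a cyclopropanol (a latent C3 ketone with a C1 radical); no stereocentre is formed.

Step 2
Reactants: 2 1-[2-(4-methoxyphenyl)propan-2-yl]cyclopropan-1-ol
Product: 3 tert-butyl({1-[2-(4-methoxyphenyl)propan-2-yl]cyclopropyl}oxy)dimethylsilane
Conditions: TBSOTf, 2,6-lutidine, CH2Cl2, 0 °C
Reagents that add atoms: tert-butyldimethylsilyl trifluoromethanesulfonate CC(C)(C)[Si](C)(C)OS(=O)(=O)C(F)(F)F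
Why: Silylation of the tertiary cyclopropanol with a silyl triflate and a hindered base should protect the acid- and base-labile cyclopropanol through the lithiation, Birch and methylenation steps.

Step 3
Reactants: 3 tert-butyl({1-[2-(4-methoxyphenyl)propan-2-yl]cyclopropyl}oxy)dimethylsilane
Product: 5 5-(2-{1-[(tert-butyldimethylsilyl)oxy]cyclopropyl}propan-2-yl)-2-methoxybenzoic acid, via aryllithium 4 (not isolated)
Conditions: n-BuLi, TMEDA, Et2O, 0 °C to rt; CO2, −78 °C; then 1 M HCl to pH 3, 0 °C
Reagents that add atoms: carbon dioxide O=C=O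
Why: Directed ortho-metalation, in which the methoxy group directs lithiation to its ortho position (the two are equivalent in the para-substituted ring) and carboxylation of 4 gives the benzoic acid whose ipso carbon becomes C9.

Step 4
Reactants: 5 5-(2-{1-[(tert-butyldimethylsilyl)oxy]cyclopropyl}propan-2-yl)-2-methoxybenzoic acid; 6 (2R)-2-(methoxymethyl)pyrrolidine
Product: 8 [5-(2-{1-[(tert-butyldimethylsilyl)oxy]cyclopropyl}propan-2-yl)-2-methoxyphenyl][(2R)-2-(methoxymethyl)pyrrolidin-1-yl]methanone, via acid chloride 7 (not isolated)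
Conditions: 1-chloro-N,N,2-trimethylprop-1-en-1-amine, CH2Cl2, 0 °C; then 6, Et3N, 0 °C to rt
Reagents that add atoms: none
Why: Amide formation through the acid chloride made under neutral conditions (no free HCl, so the silyl cyclopropyl ether should survive) attaches the chiral auxiliary that later controls C9.

Step 5
Reactants: 8 [5-(2-{1-[(tert-butyldimethylsilyl)oxy]cyclopropyl}propan-2-yl)-2-methoxyphenyl][(2R)-2-(methoxymethyl)pyrrolidin-1-yl]methanone
Product: 10 [(1S)-5-(2-{1-[(tert-butyldimethylsilyl)oxy]cyclopropyl}propan-2-yl)-2-methoxy-1-methylcyclohexa-2,5-dien-1-yl][(2R)-2-(methoxymethyl)pyrrolidin-1-yl]methanone, via potassium amide enolate 9 (not isolated)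
Conditions: K (2.2 equiv), NH3(l)/THF, t-BuOH (1 equiv), −78 °C; then MeI, −78 °C
Reagents that add atoms: iodomethane CI
Why: Birch reduction–alkylation of a chiral 2-methoxybenzamide, in which two-electron reduction with protonation para to the carboxamide (C6) gives the chelated enolate 9 and the prolinol ether auxiliary should make MeI enter on one face to set quaternary C9 (auxiliary control, sense as in the remark).

Step 6
Reactants: 10 [(1S)-5-(2-{1-[(tert-butyldimethylsilyl)oxy]cyclopropyl}propan-2-yl)-2-methoxy-1-methylcyclohexa-2,5-dien-1-yl][(2R)-2-(methoxymethyl)pyrrolidin-1-yl]methanone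
Product: 11 (2S)-4-(2-{1-[(tert-butyldimethylsilyl)oxy]cyclopropyl}propan-2-yl)-2-{[(2R)-2-(methoxymethyl)pyrrolidin-1-yl]carbonyl}-2-methylcyclohex-3-en-1-one
Conditions: oxalic acid (cat.), THF/H2O, rt
Reagents that add atoms: water O
Why: Mild acid hydrolysis of the methyl enol ether should give the C8 ketone, and because C9 is quaternary the C5=C10 alkene cannot move into conjugation.

Step 7
Reactants: 11 (2S)-4-(2-{1-[(tert-butyldimethylsilyl)oxy]cyclopropyl}propan-2-yl)-2-{[(2R)-2-(methoxymethyl)pyrrolidin-1-yl]carbonyl}-2-methylcyclohex-3-en-1-one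
Product: 12 [(1S)-3-(2-{1-[(tert-butyldimethylsilyl)oxy]cyclopropyl}propan-2-yl)-1-methyl-6-methylidenecyclohex-2-en-1-yl][(2R)-2-(methoxymethyl)pyrrolidin-1-yl]methanone
Conditions: Zn, CH2Br2, TiCl4, THF/CH2Cl2, 0 °C to rt
Reagents that add atoms: dibromomethane BrCBr
Why: Takai–Lombardo methylenation, a non-basic olefination suited to hindered enolisable ketones, turns C8 into the carbon that will carry the C8 methyl and keeps it sp2, which the face control of step 9 relies on.

Step 8
Reactants: 12 [(1S)-3-(2-{1-[(tert-butyldimethylsilyl)oxy]cyclopropyl}propan-2-yl)-1-methyl-6-methylidenecyclohex-2-en-1-yl][(2R)-2-(methoxymethyl)pyrrolidin-1-yl]methanone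
Product: 13 {(1S)-3-[2-(1-hydroxycyclopropyl)propan-2-yl]-1-methyl-6-methylidenecyclohex-2-en-1-yl}[(2R)-2-(methoxymethyl)pyrrolidin-1-yl]methanone
Conditions: Bu4NF, AcOH, THF, 0 °C to rt
Reagents that add atoms: none
Why: Fluoride cleavage of the silyl ether, buffered with acetic acid so that the free cyclopropanol is not opened by base, should unmask the radical precursor.

Step 9
Reactants: 13 {(1S)-3-[2-(1-hydroxycyclopropyl)propan-2-yl]-1-methyl-6-methylidenecyclohex-2-en-1-yl}[(2R)-2-(methoxymethyl)pyrrolidin-1-yl]methanone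
Product: 16 [(1S,8aR)-1,5,5-trimethyl-2-methylidene-6-oxo-1,2,3,5,6,7,8,8a-octahydronaphthalen-1-yl][(2R)-2-(methoxymethyl)pyrrolidin-1-yl]methanone, via ring-opened primary radical 14 (not isolated), via cyclised tertiary radical 15 (not isolated)
Conditions: Mn(acac)3 (1.3 equiv), Co(dmgBF2)2(H2O)2 (5 mol %), degassed MeCN with 10 vol % AcOH, 0.01 M, 40 °C, argon, H2 vented
Reagents that add atoms: none
Why: Proposed new method: Mn(acac)3 exchanges onto the cyclopropanol oxygen and the trivalent-manganese alkoxide collapses by β-scission to the primary β-keto radical 14 (C1), which adds to C10 of the C5=C10 alkene to give the tertiary radical 15, from which the divalent cobalt complex abstracts a C6 hydrogen (catalytic chain transfer) to form the C5=C6 alkene and a cobalt hydride that releases H2. The closest known reaction types are the trivalent-manganese ring-opening radical cyclisations of cyclopropanols and the cobaloxime-mediated radical cyclisation with dehydrocobaltation (alkyl Heck-type reaction); joining the two is the new element. Ring A closes in the 6-endo-trig mode, because 5-exo attack at C5 would build a quaternary carbon next to quaternary C4 and leave a secondary radical. The new stereocentre C10 is controlled by the C9 carboxamide, which A(1,3) strain with the C8 methylidene holds pseudoaxial, so C1 should bond on the opposite (C9-methyl) face and H10 should end cis to C11. The step needs hydrogen abstraction at C6 and not at C10, which the shielded C10–H next to quaternary C9 should secure, and it needs a termination without a C5 cation, since such a cation would be captured by the axial amide oxygen as in an iodolactonisation; this is why a cupric oxidant is not used.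

Step 10
Reactants: 16 [(1S,8aR)-1,5,5-trimethyl-2-methylidene-6-oxo-1,2,3,5,6,7,8,8a-octahydronaphthalen-1-yl][(2R)-2-(methoxymethyl)pyrrolidin-1-yl]methanone
Product: 17 [(1R,2S,8aR)-1,2,5,5-tetramethyl-6-oxo-1,2,3,5,6,7,8,8a-octahydronaphthalen-1-yl][(2R)-2-(methoxymethyl)pyrrolidin-1-yl]methanone
Conditions: H2 (1 atm), [Ir(cod)(PCy3)(py)]PF6 (5 mol %), CH2Cl2, 0 °C to rt
Reagents that add atoms: none
Why: Carboxamide-directed homogeneous hydrogenation, in which the cationic iridium catalyst binds the C11 amide oxygen and delivers H2 to the C8 methylidene from the amide face, should set C8 with its methyl cis to the C9 methyl, while the hindered trisubstituted C5=C6 alkene far from the amide should react much more slowly.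

Step 11
Reactants: 17 [(1R,2S,8aR)-1,2,5,5-tetramethyl-6-oxo-1,2,3,5,6,7,8,8a-octahydronaphthalen-1-yl][(2R)-2-(methoxymethyl)pyrrolidin-1-yl]methanone
Product: 18 [(1R,2S,6S,8aR)-6-hydroxy-1,2,5,5-tetramethyl-1,2,3,5,6,7,8,8a-octahydronaphthalen-1-yl][(2R)-2-(methoxymethyl)pyrrolidin-1-yl]methanone
Conditions: (R)-2-methyl-CBS-oxazaborolidine (0.3 equiv), catecholborane, toluene, −40 °C; then MeOH, aq. NaOH
Reagents that add atoms: none
Why: Corey–Bakshi–Shibata reduction under reagent control, in which the quaternary C4 is the large and the C2 methylene the small ketone substituent, so the (R)-catalyst should give the (3S) alcohol, and catecholborane at low temperature should leave the tertiary amide and the alkene untouched.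

Step 12
Reactants: 18 [(1R,2S,6S,8aR)-6-hydroxy-1,2,5,5-tetramethyl-1,2,3,5,6,7,8,8a-octahydronaphthalen-1-yl][(2R)-2-(methoxymethyl)pyrrolidin-1-yl]methanone
Product: 19 (2S,4aR,5R,6S)-5-(hydroxymethyl)-1,1,5,6-tetramethyl-1,2,3,4,4a,5,6,7-octahydronaphthalen-2-ol
Conditions: LiH2NBH3 (5 equiv), THF, 0 to 40 °C; then 1 M HCl, then NaOH
Reagents that add atoms: none
Why: Reduction of the tertiary amide to the primary alcohol with lithium amidotrihydroborate, a small and strongly nucleophilic hydride donor suited to amides on quaternary carbons, should free C11–OH and the auxiliary without touching any stereocentre.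

Step 13
Reactants: 19 (2S,4aR,5R,6S)-5-(hydroxymethyl)-1,1,5,6-tetramethyl-1,2,3,4,4a,5,6,7-octahydronaphthalen-2-ol; 20 isofraxidin (7-hydroxy-6,8-dimethoxy-2H-chromen-2-one)
Product: 21 7-{[(1R,2S,6S,8aR)-6-hydroxy-1,2,5,5-tetramethyl-1,2,3,5,6,7,8,8a-octahydronaphthalen-1-yl]methoxy}-6,8-dimethoxy-2H-chromen-2-one
Conditions: cyanomethylenetributylphosphorane (2 equiv), toluene, 110 °C
Reagents that add atoms: none
Why: Mitsunobu etherification with a phosphorane reagent that tolerates neopentyl alcohols at high temperature should join the acidic 7-OH of 20 to the primary C11–OH, while the secondary 3-OH beside the gem-dimethyl carbon should be too hindered to react, so no protecting group is needed and no stereocentre is touched.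

**Compound list**

1 | methyl 2-(4-methoxyphenyl)-2-methylpropanoate | COC(=O)C(C)(C)c1ccc(OC)cc1 | starting material
2 | 1-[2-(4-methoxyphenyl)propan-2-yl]cyclopropan-1-ol | OC1(CC1)C(C)(C)c1ccc(OC)cc1 | intermediate
3 | tert-butyl({1-[2-(4-methoxyphenyl)propan-2-yl]cyclopropyl}oxy)dimethylsilane | CC(C)(C)[Si](C)(C)OC1(CC1)C(C)(C)c1ccc(OC)cc1 | intermediate
4 | [5-(2-{1-[(tert-butyldimethylsilyl)oxy]cyclopropyl}propan-2-yl)-2-methoxyphenyl]lithium | COc1ccc(cc1[Li])C(C)(C)C1(CC1)O[Si](C)(C)C(C)(C)C | intermediate
5 | 5-(2-{1-[(tert-butyldimethylsilyl)oxy]cyclopropyl}propan-2-yl)-2-methoxybenzoic acid | COc1ccc(cc1C(O)=O)C(C)(C)C1(CC1)O[Si](C)(C)C(C)(C)C | intermediate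
6 | (2R)-2-(methoxymethyl)pyrrolidine | COC[C@H]1CCCN1 | starting material
7 | 5-(2-{1-[(tert-butyldimethylsilyl)oxy]cyclopropyl}propan-2-yl)-2-methoxybenzoyl chloride | COc1ccc(cc1C(Cl)=O)C(C)(C)C1(CC1)O[Si](C)(C)C(C)(C)C | intermediate
8 | [5-(2-{1-[(tert-butyldimethylsilyl)oxy]cyclopropyl}propan-2-yl)-2-methoxyphenyl][(2R)-2-(methoxymethyl)pyrrolidin-1-yl]methanone | COC[C@H]1CCCN1C(=O)c1cc(ccc1OC)C(C)(C)C1(CC1)O[Si](C)(C)C(C)(C)C | intermediate
9 | potassium amide enolate of 8 after reduction (exocyclic C9=C(OK)N, C6 as CH2, ring alkenes C5=C10 and C7=C8) | COC[C@H]1CCCN1C([O-])=C1C=C(CC=C1OC)C(C)(C)C1(CC1)O[Si](C)(C)C(C)(C)C.[K+] | intermediate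
10 | [(1S)-5-(2-{1-[(tert-butyldimethylsilyl)oxy]cyclopropyl}propan-2-yl)-2-methoxy-1-methylcyclohexa-2,5-dien-1-yl][(2R)-2-(methoxymethyl)pyrrolidin-1-yl]methanone | COC[C@H]1CCCN1C(=O)[C@@]1(C)C=C(CC=C1OC)C(C)(C)C1(CC1)O[Si](C)(C)C(C)(C)C | intermediate
11 | (2S)-4-(2-{1-[(tert-butyldimethylsilyl)oxy]cyclopropyl}propan-2-yl)-2-{[(2R)-2-(methoxymethyl)pyrrolidin-1-yl]carbonyl}-2-methylcyclohex-3-en-1-one | COC[C@H]1CCCN1C(=O)[C@@]1(C)C=C(CCC1=O)C(C)(C)C1(CC1)O[Si](C)(C)C(C)(C)C | intermediate
12 | [(1S)-3-(2-{1-[(tert-butyldimethylsilyl)oxy]cyclopropyl}propan-2-yl)-1-methyl-6-methylidenecyclohex-2-en-1-yl][(2R)-2-(methoxymethyl)pyrrolidin-1-yl]methanone | COC[C@H]1CCCN1C(=O)[C@@]1(C)C=C(CCC1=C)C(C)(C)C1(CC1)O[Si](C)(C)C(C)(C)C | intermediate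
13 | {(1S)-3-[2-(1-hydroxycyclopropyl)propan-2-yl]-1-methyl-6-methylidenecyclohex-2-en-1-yl}[(2R)-2-(methoxymethyl)pyrrolidin-1-yl]methanone | COC[C@H]1CCCN1C(=O)[C@@]1(C)C=C(CCC1=C)C(C)(C)C1(O)CC1 | intermediate
14 | ring-opened primary β-keto radical (radical at C1, C3 ketone, ring B as in 13) | COC[C@H]1CCCN1C(=O)[C@@]1(C)C=C(CCC1=C)C(C)(C)C(=O)C[CH2] | intermediate
15 | cyclised tertiary radical (C1–C10 bond formed, radical at C5) | COC[C@H]1CCCN1C(=O)[C@@]1(C)[C@@H]2CCC(=O)C(C)(C)[C]2CCC1=C | intermediate
16 | [(1S,8aR)-1,5,5-trimethyl-2-methylidene-6-oxo-1,2,3,5,6,7,8,8a-octahydronaphthalen-1-yl][(2R)-2-(methoxymethyl)pyrrolidin-1-yl]methanone | COC[C@H]1CCCN1C(=O)[C@@]1(C)[C@@H]2CCC(=O)C(C)(C)C2=CCC1=C | intermediate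
17 | [(1R,2S,8aR)-1,2,5,5-tetramethyl-6-oxo-1,2,3,5,6,7,8,8a-octahydronaphthalen-1-yl][(2R)-2-(methoxymethyl)pyrrolidin-1-yl]methanone | COC[C@H]1CCCN1C(=O)[C@@]1(C)[C@@H]2CCC(=O)C(C)(C)C2=CC[C@@H]1C | intermediate
18 | [(1R,2S,6S,8aR)-6-hydroxy-1,2,5,5-tetramethyl-1,2,3,5,6,7,8,8a-octahydronaphthalen-1-yl][(2R)-2-(methoxymethyl)pyrrolidin-1-yl]methanone | COC[C@H]1CCCN1C(=O)[C@@]1(C)[C@@H]2CC[C@H](O)C(C)(C)C2=CC[C@@H]1C | intermediate
19 | (2S,4aR,5R,6S)-5-(hydroxymethyl)-1,1,5,6-tetramethyl-1,2,3,4,4a,5,6,7-octahydronaphthalen-2-ol | OC[C@@]1(C)[C@@H]2CC[C@H](O)C(C)(C)C2=CC[C@@H]1C | intermediate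
20 | isofraxidin (7-hydroxy-6,8-dimethoxy-2H-chromen-2-one) | COc1cc2ccc(=O)oc2c(OC)c1O | starting material
21 | 7-{[(1R,2S,6S,8aR)-6-hydroxy-1,2,5,5-tetramethyl-1,2,3,5,6,7,8,8a-octahydronaphthalen-1-yl]methoxy}-6,8-dimethoxy-2H-chromen-2-one | COc1cc2ccc(=O)oc2c(OC)c1OC[C@@]1(C)[C@@H]2CC[C@H](O)C(C)(C)C2=CC[C@@H]1C | target

**Step count and risks**

Total step count: 13. Longest linear sequence: 13 steps (1 to 21); 6 and 20 enter as bought compounds.

Steps most likely to fail:

1. Step 9 (Proposed new method). What may go wrong: the cobalt complex may capture radical 14 before it cyclises, which would give the open-chain vinyl ketone; the cobalt hydride may walk the C8 methylidene into the ring; or attack at C10, next to quaternary C9, may be too slow. Fallback with known chemistry, setting out from 13: aerobic ring-opening dehydrogenation of the cyclopropanol with Pd(OAc)2 and pyridine under O2 should give the vinyl ketone F1. Heating F1 in toluene in a sealed tube with a radical inhibitor should then close ring A by a thermal type 2 intramolecular ene reaction: C1 bonds to C10 while H6 moves to C2 in a concerted way, so no cation arises at C5. Face selection rests on the same axial amide, and the sequence comes back to the route at 16.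

2. Step 13. What may go wrong: displacement at the neopentyl C11 by the doubly ortho-substituted phenoxide may be too slow, so that the activated alcohol decomposes or the phosphorane is consumed. Fallback, setting out from 19: selective sulfonylation of the primary hydroxyl with Tf2O and 2,6-di-tert-butylpyridine in CH2Cl2 at −78 °C should give the primary triflate F2. Displacement of this small, very reactive leaving group by the cesium phenoxide of 20 (Cs2CO3, DMF) comes back to the route at 21.

3. Step 12. What may go wrong: hydride addition to the shielded amide carbonyl on quaternary C9 may be incomplete, or the reduction may stall before C–N cleavage. Fallback, setting out from 18: partial reduction of the amide with Cp2Zr(H)Cl in THF should give the aldehyde F3 with release of the auxiliary. NaBH4 in MeOH then reduces F3 and comes back to the route at 19.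

Further compounds
F1 | step 9 | {(1S)-3-(2-methyl-3-oxopent-4-en-2-yl)-1-methyl-6-methylidenecyclohex-2-en-1-yl}[(2R)-2-(methoxymethyl)pyrrolidin-1-yl]methanone | COC[C@H]1CCCN1C(=O)[C@@]1(C)C=C(CCC1=C)C(C)(C)C(=O)C=C
F2 | step 13 | [(1R,2S,6S,8aR)-6-hydroxy-1,2,5,5-tetramethyl-1,2,3,5,6,7,8,8a-octahydronaphthalen-1-yl]methyl trifluoromethanesulfonate | O=S(=O)(OC[C@@]1(C)[C@@H]2CC[C@H](O)C(C)(C)C2=CC[C@@H]1C)C(F)(F)F
F3 | step 12 | (1R,2S,6S,8aR)-6-hydroxy-1,2,5,5-tetramethyl-1,2,3,5,6,7,8,8a-octahydronaphthalene-1-carbaldehyde | O=C[C@@]1(C)[C@@H]2CC[C@H](O)C(C)(C)C2=CC[C@@H]1C
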